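Compound numbers are those of the steps and of the compound list below; locants C1–C13 follow eremophilane numbering, primed locants belong to the side chain, and β is the face that carries the C5 methyl group.

## Analysis of the target

Compound 40 is a trans-fused eremophilane, that is a 4,5-dimethyl-7-isopropylidene decalin in which ring A is C1–C5 plus C10 and ring B is C5–C10. Ring A carries an equatorial 3α-acyloxy group, an equatorial 4β-methyl and the axial 5β-methyl on the quaternary ring-fusion carbon. Ring B carries the C7 isopropylidene conjugated to the C8 ketone, an equatorial 9α-hydroxyl and the axial 10α-hydrogen. The five ring stereocentres C3, C4, C5, C10 and C9 are contiguous (3R,4R,5R,9S,10R): the two methyls are cis, the ester oxygen is trans to the C4 methyl, and the C9 hydroxyl lies on the face opposite to the C5 methyl. A sixth stereocentre, C4′ (S), sits in the side chain and has to be brought in with it. The ester is a (2Z,4S)-4-[(2Z)-hex-2-enoyloxy]hex-2-enoate: two Z-enoates that isomerise when the acyl group is activated, and a γ-oxygenated Z-enoate whose free γ-hydroxy form would close to a butenolide. The α-ketol beside a cross-conjugated enone in ring B can epimerise at C9 or undergo ketol shift under base. The hard points are the quaternary C5 next to the C4 methine, the trans ring fusion, the differentiation of O3, O8 and O9, and the late attachment of the fragile side chain. The strategy rests on one feature: ring A has oxygen on C3 and ring B has oxygen on C9, directly attached to C10. Ring A can therefore be read as the adduct of a 2-silyloxydiene C2=C3–C4=C5 and a vinyl ketone C10=C1 whose carbonyl is C9, the two joined through C6–C9.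

## Retrosynthetic reasoning

**C2′=C3′.** After removal of the C9 silyl ether (40 from 39), the last skeletal bond cut is the side-chain double bond C2′=C3′, which divides 39 into the C3 phosphonoacetate 31 and the α-acyloxy aldehyde 38. Cutting the C3–O acyl bond instead would mean activating a (2Z)-enoic acid, which invites Z to E isomerisation through reversible conjugate addition of the acyl-transfer catalyst. The forward olefination must be Z-selective and must not enolise C4′ of 38 or C9 of the ketol.

**C3–O.** Ester 31 is cut at the C3–O acyl bond into alcohol 29 and phosphonoacetic acid 30. This acylation is safe because 30 has no stereogenic or geometric element. It does require that C3–OH is the only free hydroxyl, hence two silyl ethers of different lability on O3 and O9.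

**Side chain.** Aldehyde 38 goes back through alcohol 37 and silyl ether 36 to the ynoate 35, which is cut at its ester C–O bond into the mono-protected diol 33 and hex-2-ynoic acid 34. The Z double bond is made by semi-hydrogenation after the esterification, so no Z-acid is ever activated. C4′ comes unchanged from (S)-butane-1,2-diol 32.

**C7–C11.** The isopropylidene of 29 (through 28 and the aldol 26) is cut at C7–C11 into ketone 24 and acetone 25. The C8 ketone is the only function that can make C7 nucleophilic, and the silyloxy group at C9 steers enolisation to C7. The forward sequence is a directed aldol addition and a dehydration into conjugation.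

**O8 and O9.** The silyloxy ketone 24 comes from ketol 23 and this from the cis-diol 21, which is traced to the C8=C9 alkene 20. The cycloaddition leaves oxygen on C9 only, as a ketone. Passing through the alkene puts oxygen on both carbons in one step, from the face opposite to the C5 methyl, which is the configuration C9 needs. The forward sequence must then oxidise only the C8 carbinol.

**C3 and C4.** Silyl ether 20 goes back to alcohol 19, ketone 18 and the enol ether 17. C4 is set when the enol ether is unmasked and C3 when the ketone is reduced. This is done while ring B holds nothing but an alkene, so no second carbonyl competes and a dissolving-metal reduction can be used to reach the equatorial alcohol.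

**C9 ketone to alkene.** Diene 17 comes from enol triflate 16 and this from the trans ketone 15. Kinetic enolisation toward C8 leaves C10 alone, and reduction of the triflate removes the oxygen.

**Key disconnection.** The trans ketone 15 is the C10 epimer of the cis-fused ketone 14, and 14 is cut at C1–C2 and C5–C10 to the acyclic trienone 13. Both rings and the quaternary C5 arise together, the oxygen substituents are already on C3 and C9, and the tether length fixes the regiochemistry. The cycloaddition itself is expected to give the cis ring fusion; the trans fusion is reached by equilibration at C10, which is α to the C9 ketone. The forward reaction has to control the absolute configuration at C5.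

**C9–C10 and the dienol ether.** Trienone 13 is cut at C9–C10 into Weinreb amide 11 and vinylmagnesium bromide 12. This bond is made last because a vinyl ketone would not survive the enolisation that makes the diene. Dienol ether 11 comes from methyl ketone 10 by kinetic enolisation at C2.

**C5–C6.** Enone 10 is cut at the sp2–sp3 bond C5–C6 into the bromo enone 6 and the organozinc 9 derived from bromide 8. A cross-coupling with retention transfers the geometry of 6 to the tetrasubstituted alkene.

**Stereodefined bromide.** Bromo enone 6 comes from Weinreb amide 4 and methylmagnesium bromide 5, and 4 from acid 3. Acid 3 is obtained from tiglic acid 1 through dibromide 2 by anti-addition followed by anti-elimination, which fixes the alkene geometry. Bromide 8 is the amide of 4-bromobutanoyl chloride 7.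

## Alternatives that were turned down

Alternative 1: Ring B is taken as a preformed cyclohexanone, and C4–C5 and C1–C10 are cut on either side of the ring fusion. In the forward sense a copper-catalysed asymmetric conjugate addition of vinylmagnesium bromide 12 to 3-methylcyclohex-2-en-1-one A2 creates the quaternary C5. The enolate, held as its silyl enol ether, is joined in the same flask to acrolein A3 under Lewis acid activation to give keto aldehyde A1, with the chain trans to the vinyl group.
- For it: A2 and A3 are commodity chemicals, conjugate addition to β-methylcyclohexenones is a well-understood way to a quaternary centre, and the C9 carbonyl and the trans relation at C10 are in place at once.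
- Against it for 40: the key step closes no ring. Ring A must still be closed between C3 and C4, in a step that turns the vinyl terminus into the C4 methyl (for instance a reductive carbonyl–alkene cyclisation) and sets C4 cis to the C5 methyl and C3 trans to C4 without an obvious control element. A vinyl nucleophile is among the harder ones for quaternary-centre formation, and trapping a hindered enolate with A3 competes with polymerisation of A3.
- Comparison: this plan is the stronger one on the certainty of the absolute configuration at C5 and on the cost of starting materials. The cycloaddition of 13 offers in exchange both rings, the C3 oxygen and the C4 methyl carbon in their final positions in one step, and it leaves C4 to a simple protonation that thermodynamics supports.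

Alternative 2: The C4–C5 bond between the two methyl-bearing carbons is cut, and ring A is opened to the triene A5 (C5=C10–C1=C2–C3(OMe)=C4 on ring B). Irradiation above 300 nm is meant to close A5 by conrotatory 6π electrocyclisation to the cyclohexa-1,3-diene A4, the inside methyl on C5 and the outside methyl on C4 ending up cis.
- For it: it is the only plan in which the cis-vicinal dimethyl relationship follows from a symmetry rule, and it forms the most congested bond of the molecule without a reagent.
- Against it for 40: A5 needs a Z central double bond and a defined C3=C4 geometry, yet the light that closes the ring also scrambles double-bond geometry, reopens A4 and drives hydrogen shifts, so a photostationary mixture is likely. The sense of conrotation, and with it the absolute configuration, rests only on the remote C9 silyloxy group. A4 still lacks the C10 hydrogen, which a later reduction of C1=C10 must place trans.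
- Comparison: the photochemical plan is stronger on the C4/C5 relationship. The cycloaddition of 13 puts a catalyst in charge of the absolute configuration, does not need a geometrically pure triene to survive irradiation, and delivers C9 as a ketone that is directly usable for the C8/C9 oxidation pattern.

Alternative 3: The whole bicyclic skeleton is taken from an enzyme. (+)-Aristolochene A6 is traced through the biosynthetic cascade to (2E,6E)-farnesyl diphosphate A7. A magnesium-dependent aristolochene synthase (a class 1 sesquiterpene cyclase) ionises A7, closes the ten-membered ring, forms C5–C10 across it and finishes with a 1,2-hydride and a 1,2-methyl shift that place the methyls on C4 and C5.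
- For it: one step without protecting groups gives both rings, all fifteen carbons and the 4β,5β-dimethyl array in the absolute configuration of 40.
- Against it for 40: A6 carries no oxygen. C3 is an unactivated methylene that would need site- and face-selective hydroxylation, the C9=C10 double bond must be turned into the trans C10–H, 9α-hydroxy-8-ketone array, and the isopropenyl group must be moved into conjugation. The route also needs enzyme production, a supply of A7 and handling of a volatile hydrocarbon.
- Comparison: on skeleton construction and on C4/C5 stereochemistry the enzymatic plan is clearly stronger. The chosen strategy offers oxygen on C3 and C9 built into the cycloaddition partners, so that every later change of oxidation state happens next to existing functionality and not at remote C–H bonds.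

Key step: step 9

Remark on the chemistry: the oxazaborolidinium catalyst is taken to follow the usual α-C–H···O binding model for enones; the enantiomer of this prolinol-derived catalyst that gives the drawn configuration of 14 is used.

Remark on the chemistry: acid 30 is taken as a purchasable reagent; it is otherwise one saponification away from its commercial methyl ester.

## Route

Step 1
Reactants: 1 tiglic acid [(E)-2-methylbut-2-enoic acid]
Product: 2 (2R*,3S*)-2,3-dibromo-2-methylbutanoic acid (racemic)
Conditions: Br2, CH2Cl2, 0 °C → rt
Reagents that add atoms: bromine, BrBr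
Why: Electrophilic anti-addition of bromine through the bromonium ion converts the alkene geometry into one relative configuration of the dibromide, which step 2 needs.

Step 2
Reactants: 2 (2R*,3S*)-2,3-dibromo-2-methylbutanoic acid
Product: 3 (E)-3-bromo-2-methylbut-2-enoic acid
Conditions: KOH, MeOH, reflux; then HCl (aq)
Reagents that add atoms: none
Why: E2 dehydrobromination: C2 has no hydrogen, so the C3 hydrogen and the C2 bromine leave anti-periplanar, which from this diastereomer places the remaining bromine trans to the carboxyl group (3 is the classical 3-bromoangelic acid).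

Step 3
Reactants: 3 (E)-3-bromo-2-methylbut-2-enoic acid
Product: 4 (E)-3-bromo-N-methoxy-N,2-dimethylbut-2-enamide
Conditions: 1,1'-carbonyldiimidazole, CH2Cl2, rt; then MeNHOMe·HCl
Reagents that add atoms: N,O-dimethylhydroxylamine hydrochloride, CNOC.Cl
Why: Amide formation through the acyl imidazole; no strong acid or heat is used, so the β-bromo acrylate keeps its geometry.

Step 4
Reactants: 4 (E)-3-bromo-N-methoxy-N,2-dimethylbut-2-enamide; 5 methylmagnesium bromide
Product: 6 (E)-4-bromo-3-methylpent-3-en-2-one
Conditions: THF, -20 → 0 °C; NH4Cl (aq)
Reagents that add atoms: none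
Why: Weinreb ketone synthesis: the chelated tetrahedral intermediate lasts until the quench, so one methyl group is added and the vinyl bromide is untouched at this temperature.

Step 5
Reactants: 7 4-bromobutanoyl chloride
Product: 8 4-bromo-N-methoxy-N-methylbutanamide
Conditions: MeNHOMe·HCl, pyridine, CH2Cl2, 0 °C
Reagents that add atoms: N,O-dimethylhydroxylamine hydrochloride, CNOC.Cl
Why: Acylation of the amine by the acid chloride; the primary bromide is inert under these conditions.

Step 6
Reactants: 8 4-bromo-N-methoxy-N-methylbutanamide; 6 (E)-4-bromo-3-methylpent-3-en-2-one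
Product: 10 (E)-N-methoxy-N,5,6-trimethyl-7-oxooct-5-enamide, via organozinc bromide 9 (not isolated)
Conditions: Zn dust, I2 (cat.), N,N-dimethylacetamide, 80 °C; then 6, PdCl2(dppf) (3 mol%), THF, 40 °C
Reagents that add atoms: none
Why: Negishi sp3–sp2 coupling: zinc inserts into the C–Br bond of 8, and oxidative addition of the activated vinyl bromide to zerovalent palladium and reductive elimination both go with retention, so the chain ends up trans to the acetyl group; the amide is tolerated by the organozinc.

Step 7
Reactants: 10 (E)-N-methoxy-N,5,6-trimethyl-7-oxooct-5-enamide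
Product: 11 (5E)-N-methoxy-N,5,6-trimethyl-7-[(triisopropylsilyl)oxy]octa-5,7-dienamide
Conditions: LiN(iPr)2, THF, -78 °C; then iPr3SiOSO2CF3, -78 → 0 °C
Reagents that add atoms: triisopropylsilyl trifluoromethanesulfonate, CC(C)[Si](OS(=O)(=O)C(F)(F)F)(C(C)C)C(C)C
Why: Kinetic deprotonation of the enone at its α′ methyl group (C2) and O-silylation of the cross-conjugated enolate; the methyl ketone is far more acidic than the amide α-methylene, and no cationic intermediate forms that could scramble the C4=C5 geometry.

Step 8
Reactants: 11 (5E)-N-methoxy-N,5,6-trimethyl-7-[(triisopropylsilyl)oxy]octa-5,7-dienamide; 12 vinylmagnesium bromide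
Product: 13 (7E)-7,8-dimethyl-9-[(triisopropylsilyl)oxy]deca-1,7,9-trien-3-one
Conditions: THF, -78 → 0 °C; inverse quench into cold 1 M HCl/Et2O; used without delay
Reagents that add atoms: none
Why: Weinreb ketone synthesis releases the vinyl ketone only on hydrolysis of the chelate; quenching into cold acid protonates the liberated amine before it can add to the enone, and the hindered triisopropylsilyl enol ether tolerates the short contact with dilute acid.

Step 9
Reactants: 13 (7E)-7,8-dimethyl-9-[(triisopropylsilyl)oxy]deca-1,7,9-trien-3-one
Product: 14 cis-fused (5S,10S)-3-[(triisopropylsilyl)oxy]-11,12,13-trinoreremophil-3-en-9-one (5β-methyl, 10β-H)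
Conditions: N-protonated 3,3-diphenyl-1-(o-tolyl)tetrahydro-1H,3H-pyrrolo[1,2-c][1,3,2]oxazaborole bis(trifluoromethanesulfonyl)imide, [C24H25BNO][N(SO2CF3)2] (20 mol%, as the enantiomer that leads to the 5S,10S adduct), CH2Cl2 (0.01 M), -78 → -40 °C; Et3N quench
Reagents that add atoms: none
Why: The boron of the oxazaborolidinium cation binds the C9 carbonyl and lowers the LUMO of the vinyl ketone, so the electron-rich C2 terminus of the silyloxydiene bonds to C1 first and C5–C10 follows within one strongly asynchronous [4+2] event, at the limit a Mukaiyama–Michael addition followed by closure of the boron enolate onto the silyloxyallyl cation. The closest known reaction type is the oxazaborolidinium-catalysed Diels–Alder reaction of 2-silyloxydienes with enones, including intramolecular cases with the activating carbonyl in the tether. Ring A is the new cyclohexene, built from diene carbons C2–C5 and dienophile carbons C1 and C10 with the enol ether left at C3=C4; ring B closes through the four-atom tether C6–C9 in the type 1 intramolecular mode, C5–C10 being its ring-closing bond. The regiochemistry is fixed by the tether and agrees with the para preference of a 2-oxygenated diene. C10 is formed on the enone face left open by the catalyst, and C5 is tied to it by the endo placement of the tethered carbonyl under the diene, which gives the cis ring fusion. The step therefore needs face selectivity at the dienophile and a single tether topology, because an exo (trans-fused) by-product would have the opposite configuration at C5 and has to be removed by chromatography before step 10; the rigid catalyst pocket and the endo preference of a ketone inside the tether should secure both. High dilution and low temperature hold back intermolecular Michael addition of the diene to the vinyl ketone, and the triisopropylsilyl group keeps the enol ether intact under the strongly acidic catalyst.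

Step 10
Reactants: 14 cis-fused (5S,10S)-3-[(triisopropylsilyl)oxy]-11,12,13-trinoreremophil-3-en-9-one
Product: 15 trans-fused (5S,10R)-3-[(triisopropylsilyl)oxy]-11,12,13-trinoreremophil-3-en-9-one (5β-methyl, 10α-H)
Conditions: DBU, toluene, 60 °C; cis isomer recycled
Reagents that add atoms: none
Why: Epimerisation through the C9 enolate, C10 being the only enolisable stereocentre; the trans isomer should be favoured because its axial C5 methyl meets only two syn-axial hydrogens (C3 and C9 are trigonal) while the cis isomer keeps the extra gauche interactions of a cis-decalin, and reprotonation at C10 anti to the C5 methyl leads the same way.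

Step 11
Reactants: 15 trans-fused (5S,10R)-3-[(triisopropylsilyl)oxy]-11,12,13-trinoreremophil-3-en-9-one
Product: 16 3-[(triisopropylsilyl)oxy]-11,12,13-trinoreremophila-3,8-dien-9-yl trifluoromethanesulfonate (5β-methyl, 10α-H)
Conditions: LiN(iPr)2, THF, -78 °C; then PhN(SO2CF3)2, -78 → 0 °C
Reagents that add atoms: N-phenylbis(trifluoromethanesulfonimide), O=S(=O)(N(c1ccccc1)S(=O)(=O)C(F)(F)F)C(F)(F)F
Why: Kinetic enolisation takes the less hindered C8 methylene and not the C10 methine, so C10 is not touched, and O-sulfonylation fixes the C8=C9 enol triflate.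

Step 12
Reactants: 16 3-[(triisopropylsilyl)oxy]-11,12,13-trinoreremophila-3,8-dien-9-yl trifluoromethanesulfonate
Product: 17 3-[(triisopropylsilyl)oxy]-11,12,13-trinoreremophila-3,8-diene (5β-methyl, 10α-H)
Conditions: Pd(OAc)2 (5 mol%), PPh3, HCO2H, Bu3N, DMF, 60 °C
Reagents that add atoms: none
Why: Palladium-catalysed formate reduction of the enol triflate (oxidative addition, formate exchange, decarboxylation to the palladium hydride, reductive elimination) replaces C9–O by C9–H; the amine-buffered medium leaves the silyl enol ether intact.

Step 13
Reactants: 17 3-[(triisopropylsilyl)oxy]-11,12,13-trinoreremophila-3,8-diene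
Product: 18 11,12,13-trinoreremophil-8-en-3-one (4β,5β-dimethyl, 10α-H)
Conditions: Bu4NF, AcOH, THF, 0 °C
Reagents that add atoms: none
Why: Fluoride cleaves the O–Si bond and the enolate is protonated at C4 on the α face, axially and anti to the C5 methyl, which gives the equatorial 4β-methyl; this is also the more stable epimer, so any 4α isomer can be equilibrated with base.

Step 14
Reactants: 18 11,12,13-trinoreremophil-8-en-3-one
Product: 19 11,12,13-trinoreremophil-8-en-3α-ol (4β,5β-dimethyl, 10α-H)
Conditions: Li, NH3 (l), THF, MeOH, -78 °C; then NH4Cl
Reagents that add atoms: none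
Why: Dissolving-metal reduction through the ketyl and the carbinyl anion gives the thermodynamically preferred equatorial 3α-alcohol, since the axial 3β-alcohol would be syn-axial to the C5 methyl; the isolated C8=C9 double bond is not reduced.

Step 15
Reactants: 19 11,12,13-trinoreremophil-8-en-3α-ol
Product: 20 3α-(triethylsilyloxy)-11,12,13-trinoreremophil-8-ene
Conditions: Et3SiCl, imidazole, DMF, 0 °C → rt
Reagents that add atoms: chlorotriethylsilane, CC[Si](Cl)(CC)CC
Why: Silylation of the only hydroxyl; the triethylsilyl ether survives steps 16 to 20 and can later be removed beside the tert-butyldimethylsilyl ether on O9.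

Step 16
Reactants: 20 3α-(triethylsilyloxy)-11,12,13-trinoreremophil-8-ene
Product: 21 3α-(triethylsilyloxy)-11,12,13-trinoreremophilane-8α,9α-diol
Conditions: OsO4 (2 mol%), N-methylmorpholine N-oxide, acetone/H2O, rt
Reagents that add atoms: N-methylmorpholine N-oxide, C[N+]1([O-])CCOCC1; water, O
Why: Upjohn syn-dihydroxylation: OsO4 adds on the α face because the axial C5 methyl, 1,3 to C9, shields the β face (the same bias as in 2-ene steroids with an angular methyl), so both hydroxyls are α and C9 receives its final configuration.

Step 17
Reactants: 21 3α-(triethylsilyloxy)-11,12,13-trinoreremophilane-8α,9α-diol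
Product: 23 9α-hydroxy-3α-(triethylsilyloxy)-11,12,13-trinoreremophilan-8-one, via stannylene acetal 22 (not isolated)
Conditions: Bu2SnO, toluene, reflux (-H2O); then Br2, 4 Å molecular sieves, CH2Cl2, 0 °C → rt
Reagents that add atoms: none
Why: Brominolysis of a dibutylstannylene acetal oxidises one carbinol of a 1,2-diol to the ketone; in cis-diols on a chair the axial carbinol is the one oxidised, here C8 (8α-OH axial, 9α-OH equatorial and more hindered), and the net reaction forms Bu2SnBr2 and no free acid.

Step 18
Reactants: 23 9α-hydroxy-3α-(triethylsilyloxy)-11,12,13-trinoreremophilan-8-one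
Product: 24 9α-(tert-butyldimethylsilyloxy)-3α-(triethylsilyloxy)-11,12,13-trinoreremophilan-8-one
Conditions: t-BuMe2SiOSO2CF3, 2,6-lutidine, CH2Cl2, -78 → 0 °C
Reagents that add atoms: tert-butyldimethylsilyl trifluoromethanesulfonate, CC(C)(C)[Si](C)(C)OS(=O)(=O)C(F)(F)F
Why: Silylation of the hindered α-hydroxy ketone with the silyl triflate; the ether prevents ketol shift and leaves C7 as the only easily enolised position.

Step 19
Reactants: 24 9α-(tert-butyldimethylsilyloxy)-3α-(triethylsilyloxy)-11,12,13-trinoreremophilan-8-one; 25 acetone
Product: 26 9α-(tert-butyldimethylsilyloxy)-11-hydroxy-3α-(triethylsilyloxy)eremophilan-8-one (mixture at C7)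
Conditions: LiN(iPr)2, THF, -78 °C; ZnCl2; then acetone, -78 → -40 °C; NH4Cl (aq)
Reagents that add atoms: none
Why: Kinetic deprotonation occurs at the C7 methylene and not at the silyloxy-bearing C9 methine; the zinc enolate adds to acetone in a directed aldol addition and the chelated zinc aldolate resists retro-aldol cleavage; the C7 configuration is lost in step 20.

Step 20
Reactants: 26 9α-(tert-butyldimethylsilyloxy)-11-hydroxy-3α-(triethylsilyloxy)eremophilan-8-one
Product: 28 9α-(tert-butyldimethylsilyloxy)-3α-(triethylsilyloxy)eremophil-7(11)-en-8-one, via tertiary mesylate 27 (not isolated)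
Conditions: MeSO2Cl, Et3N, CH2Cl2, 0 °C; then DBU, rt
Reagents that add atoms: none
Why: Sulfonylation of the tertiary alcohol through the sulfene and E1cB elimination through the C8 enolate give the conjugated tetrasubstituted isopropylidene; DBU also brings any deconjugated isopropenyl isomer into conjugation.

Step 21
Reactants: 28 9α-(tert-butyldimethylsilyloxy)-3α-(triethylsilyloxy)eremophil-7(11)-en-8-one
Product: 29 9α-(tert-butyldimethylsilyloxy)-3α-hydroxyeremophil-7(11)-en-8-one
Conditions: pyridinium p-toluenesulfonate, MeOH/CH2Cl2, 0 °C
Reagents that add atoms: none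
Why: Acid-catalysed methanolysis removes the triethylsilyl ether much faster than the hindered secondary tert-butyldimethylsilyl ether, so only the C3 hydroxyl is set free.

Step 22
Reactants: 29 9α-(tert-butyldimethylsilyloxy)-3α-hydroxyeremophil-7(11)-en-8-one; 30 [bis(2,2,2-trifluoroethoxy)phosphoryl]acetic acid
Product: 31 9α-(tert-butyldimethylsilyloxy)-8-oxoeremophil-7(11)-en-3α-yl [bis(2,2,2-trifluoroethoxy)phosphoryl]acetate
Conditions: N-(3-dimethylaminopropyl)-N′-ethylcarbodiimide hydrochloride, 4-(dimethylamino)pyridine (cat.), CH2Cl2, 0 °C → rt
Reagents that add atoms: none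
Why: Carbodiimide (Steglich) esterification; phosphonoacetic acids acylate hindered secondary alcohols well, and the acid has no stereogenic or geometric element at risk.

Step 23
Reactants: 32 (S)-butane-1,2-diol
Product: 33 (S)-1-(tert-butyldimethylsilyloxy)butan-2-ol
Conditions: t-BuMe2SiCl, imidazole, CH2Cl2, -20 → 0 °C
Reagents that add atoms: tert-butylchlorodimethylsilane, CC(C)(C)[Si](C)(C)Cl
Why: Selective silylation of the primary hydroxyl on steric grounds; C2 keeps the S configuration that becomes C4′.

Step 24
Reactants: 33 (S)-1-(tert-butyldimethylsilyloxy)butan-2-ol; 34 hex-2-ynoic acid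
Product: 35 (S)-1-(tert-butyldimethylsilyloxy)butan-2-yl hex-2-ynoate
Conditions: N,N′-dicyclohexylcarbodiimide, 4-(dimethylamino)pyridine (cat.), CH2Cl2, -20 → 0 °C
Reagents that add atoms: none
Why: Steglich esterification with the alkynoic acid, which has no double-bond geometry to lose on activation; the carbinol C–O bond is not broken, so the configuration is retained.

Step 25
Reactants: 35 (S)-1-(tert-butyldimethylsilyloxy)butan-2-yl hex-2-ynoate
Product: 36 (S)-1-(tert-butyldimethylsilyloxy)butan-2-yl (Z)-hex-2-enoate
Conditions: H2 (1 atm), Pd/CaCO3 poisoned with Pb(OAc)2, quinoline, EtOAc, rt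
Reagents that add atoms: none
Why: Lindlar semi-hydrogenation adds hydrogen syn on the catalyst surface and stops at the alkene, giving the (Z)-enoate.

Step 26
Reactants: 36 (S)-1-(tert-butyldimethylsilyloxy)butan-2-yl (Z)-hex-2-enoate
Product: 37 (S)-1-hydroxybutan-2-yl (Z)-hex-2-enoate
Conditions: HF·pyridine, THF, 0 °C
Reagents that add atoms: none
Why: Fluoride cleavage of the primary silyl ether under weakly acidic conditions, which avoid the 1,2-acyl migration that basic fluoride sources promote.

Step 27
Reactants: 37 (S)-1-hydroxybutan-2-yl (Z)-hex-2-enoate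
Product: 38 (S)-1-oxobutan-2-yl (Z)-hex-2-enoate
Conditions: Dess–Martin periodinane, NaHCO3, CH2Cl2, 0 °C; used at once
Reagents that add atoms: none
Why: Dess–Martin oxidation of the primary alcohol under near-neutral conditions, so the α-acyloxy stereocentre is not enolised.

Step 28
Reactants: 31 9α-(tert-butyldimethylsilyloxy)-8-oxoeremophil-7(11)-en-3α-yl [bis(2,2,2-trifluoroethoxy)phosphoryl]acetate; 38 (S)-1-oxobutan-2-yl (Z)-hex-2-enoate
Product: 39 9α-(tert-butyldimethylsilyloxy)-8-oxoeremophil-7(11)-en-3α-yl (2Z,4S)-4-[(2Z)-hex-2-enoyloxy]hex-2-enoate
Conditions: KN(SiMe3)2, 18-crown-6, THF, -78 °C; then 38, -78 °C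
Reagents that add atoms: none
Why: Still–Gennari olefination: the electron-poor bis(trifluoroethyl) phosphonate with a dissociated potassium counter-ion eliminates quickly from the kinetically formed adduct and gives the (Z)-enoate; the phosphonate is far more acidic than C9–H or the aldehyde α-hydrogen, so it is deprotonated first and no free base remains when 38 is added.

Step 29
Reactants: 39 9α-(tert-butyldimethylsilyloxy)-8-oxoeremophil-7(11)-en-3α-yl (2Z,4S)-4-[(2Z)-hex-2-enoyloxy]hex-2-enoate
Product: 40 (3R,4R,5R,9S,10R)-9-hydroxy-8-oxoeremophil-7(11)-en-3-yl (2Z,4S)-4-[(2Z)-hex-2-enoyloxy]hex-2-enoate (CNP0170141.1)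
Conditions: HF·pyridine, pyridine, THF, 0 °C → rt
Reagents that add atoms: none
Why: Fluoride cleavage of the remaining silyl ether under buffered acidic conditions, which do not isomerise the Z-enoates, open the esters or epimerise the ketol.

## Compound list

1 | tiglic acid, (E)-2-methylbut-2-enoic acid | C/C=C(\C)C(=O)O | starting material
2 | (2R*,3S*)-2,3-dibromo-2-methylbutanoic acid (racemic, one enantiomer drawn) | C[C@@H](Br)[C@@](C)(Br)C(=O)O | intermediate
3 | (E)-3-bromo-2-methylbut-2-enoic acid | C/C(Br)=C(/C)C(=O)O | intermediate
4 | (E)-3-bromo-N-methoxy-N,2-dimethylbut-2-enamide | C/C(Br)=C(/C)C(=O)N(C)OC | intermediate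
5 | methylmagnesium bromide | C[Mg]Br | starting material
6 | (E)-4-bromo-3-methylpent-3-en-2-one | C/C(Br)=C(/C)C(C)=O | intermediate
7 | 4-bromobutanoyl chloride | O=C(Cl)CCCBr | starting material
8 | 4-bromo-N-methoxy-N-methylbutanamide | CON(C)C(=O)CCCBr | intermediate
9 | [4-[methoxy(methyl)amino]-4-oxobutyl]zinc bromide | CON(C)C(=O)CCC[Zn]Br | intermediate (not isolated)
10 | (E)-N-methoxy-N,5,6-trimethyl-7-oxooct-5-enamide | CON(C)C(=O)CCC/C(C)=C(\C)C(C)=O | intermediate
11 | (5E)-N-methoxy-N,5,6-trimethyl-7-[(triisopropylsilyl)oxy]octa-5,7-dienamide | CON(C)C(=O)CCC/C(C)=C(\C)C(=C)O[Si](C(C)C)(C(C)C)C(C)C | intermediate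
12 | vinylmagnesium bromide | C=C[Mg]Br | starting material
13 | (7E)-7,8-dimethyl-9-[(triisopropylsilyl)oxy]deca-1,7,9-trien-3-one | C=CC(=O)CCC/C(C)=C(\C)C(=C)O[Si](C(C)C)(C(C)C)C(C)C | intermediate
14 | cis-fused (5S,10S)-3-[(triisopropylsilyl)oxy]-11,12,13-trinoreremophil-3-en-9-one (5β-methyl, 10β-H) | CC(C)[Si](C(C)C)(C(C)C)OC1=C(C)[C@@]2(C)CCCC(=O)[C@H]2CC1 | intermediate
15 | trans-fused (5S,10R)-3-[(triisopropylsilyl)oxy]-11,12,13-trinoreremophil-3-en-9-one (5β-methyl, 10α-H) | CC(C)[Si](C(C)C)(C(C)C)OC1=C(C)[C@@]2(C)CCCC(=O)[C@@H]2CC1 | intermediate
16 | 3-[(triisopropylsilyl)oxy]-11,12,13-trinoreremophila-3,8-dien-9-yl trifluoromethanesulfonate (5β-methyl, 10α-H) | CC(C)[Si](C(C)C)(C(C)C)OC1=C(C)[C@@]2(C)CCC=C(OS(=O)(=O)C(F)(F)F)[C@@H]2CC1 | intermediate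
17 | 3-[(triisopropylsilyl)oxy]-11,12,13-trinoreremophila-3,8-diene (5β-methyl, 10α-H) | CC(C)[Si](C(C)C)(C(C)C)OC1=C(C)[C@@]2(C)CCC=C[C@@H]2CC1 | intermediate
18 | 11,12,13-trinoreremophil-8-en-3-one (4β,5β-dimethyl, 10α-H) | O=C1CC[C@H]2C=CCC[C@]2(C)[C@H]1C | intermediate
19 | 11,12,13-trinoreremophil-8-en-3α-ol (4β,5β-dimethyl, 10α-H) | O[C@@H]1CC[C@H]2C=CCC[C@]2(C)[C@H]1C | intermediate
20 | 3α-(triethylsilyloxy)-11,12,13-trinoreremophil-8-ene | CC[Si](CC)(CC)O[C@@H]1CC[C@H]2C=CCC[C@]2(C)[C@H]1C | intermediate
21 | 3α-(triethylsilyloxy)-11,12,13-trinoreremophilane-8α,9α-diol | CC[Si](CC)(CC)O[C@@H]1CC[C@H]2[C@H](O)[C@H](O)CC[C@]2(C)[C@H]1C | intermediate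
22 | 8α,9α-O-dibutylstannylene acetal of 21 (drawn as monomer) | CC[Si](CC)(CC)O[C@@H]1CC[C@H]2[C@@H]3O[Sn](CCCC)(CCCC)O[C@@H]3CC[C@]2(C)[C@H]1C | intermediate (not isolated)
23 | 9α-hydroxy-3α-(triethylsilyloxy)-11,12,13-trinoreremophilan-8-one | CC[Si](CC)(CC)O[C@@H]1CC[C@H]2[C@H](O)C(=O)CC[C@]2(C)[C@H]1C | intermediate
24 | 9α-(tert-butyldimethylsilyloxy)-3α-(triethylsilyloxy)-11,12,13-trinoreremophilan-8-one | CC[Si](CC)(CC)O[C@@H]1CC[C@H]2[C@H](O[Si](C)(C)C(C)(C)C)C(=O)CC[C@]2(C)[C@H]1C | intermediate
25 | acetone | CC(C)=O | starting material
26 | 9α-(tert-butyldimethylsilyloxy)-11-hydroxy-3α-(triethylsilyloxy)eremophilan-8-one (mixture at C7) | CC[Si](CC)(CC)O[C@@H]1CC[C@H]2[C@H](O[Si](C)(C)C(C)(C)C)C(=O)C(C(C)(C)O)C[C@]2(C)[C@H]1C | intermediate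
27 | 11-methanesulfonate of 26 | CC[Si](CC)(CC)O[C@@H]1CC[C@H]2[C@H](O[Si](C)(C)C(C)(C)C)C(=O)C(C(C)(C)OS(C)(=O)=O)C[C@]2(C)[C@H]1C | intermediate (not isolated)
28 | 9α-(tert-butyldimethylsilyloxy)-3α-(triethylsilyloxy)eremophil-7(11)-en-8-one | CC[Si](CC)(CC)O[C@@H]1CC[C@H]2[C@H](O[Si](C)(C)C(C)(C)C)C(=O)C(=C(C)C)C[C@]2(C)[C@H]1C | intermediate
29 | 9α-(tert-butyldimethylsilyloxy)-3α-hydroxyeremophil-7(11)-en-8-one | O[C@@H]1CC[C@H]2[C@H](O[Si](C)(C)C(C)(C)C)C(=O)C(=C(C)C)C[C@]2(C)[C@H]1C | intermediate
30 | [bis(2,2,2-trifluoroethoxy)phosphoryl]acetic acid | OC(=O)CP(=O)(OCC(F)(F)F)OCC(F)(F)F | starting material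
31 | 9α-(tert-butyldimethylsilyloxy)-8-oxoeremophil-7(11)-en-3α-yl [bis(2,2,2-trifluoroethoxy)phosphoryl]acetate | O=C(CP(=O)(OCC(F)(F)F)OCC(F)(F)F)O[C@@H]1CC[C@H]2[C@H](O[Si](C)(C)C(C)(C)C)C(=O)C(=C(C)C)C[C@]2(C)[C@H]1C | intermediate
32 | (S)-butane-1,2-diol | CC[C@H](O)CO | starting material
33 | (S)-1-(tert-butyldimethylsilyloxy)butan-2-ol | CC[C@H](O)CO[Si](C)(C)C(C)(C)C | intermediate
34 | hex-2-ynoic acid | CCCC#CC(=O)O | starting material
35 | (S)-1-(tert-butyldimethylsilyloxy)butan-2-yl hex-2-ynoate | CCCC#CC(=O)O[C@@H](CC)CO[Si](C)(C)C(C)(C)C | intermediate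
36 | (S)-1-(tert-butyldimethylsilyloxy)butan-2-yl (Z)-hex-2-enoate | CCC/C=C\C(=O)O[C@@H](CC)CO[Si](C)(C)C(C)(C)C | intermediate
37 | (S)-1-hydroxybutan-2-yl (Z)-hex-2-enoate | CCC/C=C\C(=O)O[C@@H](CC)CO | intermediate
38 | (S)-1-oxobutan-2-yl (Z)-hex-2-enoate | CCC/C=C\C(=O)O[C@@H](CC)C=O | intermediate
39 | 9α-(tert-butyldimethylsilyloxy)-8-oxoeremophil-7(11)-en-3α-yl (2Z,4S)-4-[(2Z)-hex-2-enoyloxy]hex-2-enoate | CCC/C=C\C(=O)O[C@H](/C=C\C(=O)O[C@@H]1CC[C@H]2[C@H](O[Si](C)(C)C(C)(C)C)C(=O)C(=C(C)C)C[C@]2(C)[C@H]1C)CC | intermediate
40 | (3R,4R,5R,9S,10R)-9-hydroxy-8-oxoeremophil-7(11)-en-3-yl (2Z,4S)-4-[(2Z)-hex-2-enoyloxy]hex-2-enoate | CCC/C=C\C(=O)O[C@H](/C=C\C(=O)O[C@@H]1CC[C@H]2[C@H](O)C(=O)C(=C(C)C)C[C@]2(C)[C@H]1C)CC | target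

## Step count and least certain steps

Total step count: 29. Longest linear sequence: 23 steps (steps 1–4, 6–22, 28 and 29, from tiglic acid 1 to 40).

**Step 9 (key step).** The ring closure at the fully substituted diene terminus may be slow, which would let intermolecular Michael addition of the diene to the vinyl ketone or loss of the silyl group take over. Face selectivity or endo selectivity may also be incomplete, which lowers the enantiomeric purity after step 10. Fallback: the fallback sets out from 13 and gives up catalyst control. Cyclisation with dimethylaluminium chloride, Me2AlCl, in CH2Cl2 at -78 °C should give the racemic cis-fused adduct F1, and DBU in toluene then gives the racemic trans-fused ketone F2. F2 is resolved by preparative chromatography on a chiral stationary phase, and the (5S,10R) enantiomer rejoins the route at 15.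

**Step 10.** The angular methyl narrows the energy gap between cis- and trans-fused ketones, so the equilibration may stall with a large share of cis isomer. Fallback: starting from 14, the more substituted enol ether is made under equilibrating silylation conditions (Me3SiCl, NaI, Et3N, MeCN, 60 °C), giving the C9=C10 bis-silyl dienol ether F3. Methyllithium in THF cleaves the trimethylsilyl group to the lithium enolate, and protonation at -78 °C occurs axially on the α face, anti to the C5 methyl. This kinetic protonation, not an equilibrium, delivers 15.

**Step 14.** Electron-transfer reduction may give incomplete equatorial selectivity or pinacol-type dimerisation. Fallback: from 18, LiBH(s-Bu)3 in THF at -78 °C attacks from the open α face and gives the axial 3β-alcohol F4. A Mitsunobu reaction with 4-nitrobenzoic acid (PPh3, diisopropyl azodicarboxylate) inverts C3 to the 3α-4-nitrobenzoate F5, and K2CO3 in MeOH releases 19.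

**Step 17.** Oxidation may occur at the wrong carbinol or run on to the diketone, and traces of acid may remove the triethylsilyl ether. Fallback: the two hydroxyls of 21 are told apart by protection instead of by oxidation rate. Trimethyl orthoacetate with catalytic camphorsulfonic acid gives the cyclic orthoester, whose mild aqueous opening leaves the ester on the axial oxygen, that is the 8α-acetate 9α-alcohol F6. Silylation of O9 (t-BuMe2SiOSO2CF3, 2,6-lutidine) gives F7, K2CO3 in MeOH removes the acetate to give the 8α-alcohol F8, and Dess–Martin oxidation of F8 returns to the route at 24.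

**Step 28.** Z selectivity may be incomplete at a stage where isomers are hard to separate, the α-acyloxy aldehyde may enolise and erode C4′, and the potassium phosphonate may attack the base-sensitive ketol. Fallback: the olefination is moved off the scaffold. Aldehyde 38 is treated with tert-butyl [bis(2,2,2-trifluoroethoxy)phosphoryl]acetate under the same Still–Gennari conditions to give the tert-butyl ester F9, which is purified to a single Z,Z isomer. Trifluoroacetic acid in CH2Cl2 gives the acid F10. F10 is then joined to alcohol 29 through its mixed anhydride with 2,4,6-trichlorobenzoyl chloride (Et3N, then 4-(dimethylamino)pyridine at low temperature), which rejoins the route at 39.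

## Further compounds

F1 | step 9 | racemic cis-fused 3-[(triisopropylsilyl)oxy]-11,12,13-trinoreremophil-3-en-9-one (racemate of 14, one enantiomer drawn) | CC(C)[Si](C(C)C)(C(C)C)OC1=C(C)[C@@]2(C)CCCC(=O)[C@H]2CC1
F2 | step 9 | racemic trans-fused 3-[(triisopropylsilyl)oxy]-11,12,13-trinoreremophil-3-en-9-one (racemate of 15, one enantiomer drawn) | CC(C)[Si](C(C)C)(C(C)C)OC1=C(C)[C@@]2(C)CCCC(=O)[C@@H]2CC1
F3 | step 10 | 3-[(triisopropylsilyl)oxy]-9-(trimethylsilyloxy)-11,12,13-trinoreremophila-3,9-diene (5β-methyl) | CC(C)[Si](C(C)C)(C(C)C)OC1=C(C)[C@@]2(C)CCCC(O[Si](C)(C)C)=C2CC1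
F4 | step 14 | 11,12,13-trinoreremophil-8-en-3β-ol (4β,5β-dimethyl, 10α-H) | O[C@H]1CC[C@H]2C=CCC[C@]2(C)[C@H]1C
F5 | step 14 | 11,12,13-trinoreremophil-8-en-3α-yl 4-nitrobenzoate | O=C(O[C@@H]1CC[C@H]2C=CCC[C@]2(C)[C@H]1C)c1ccc(cc1)[N+](=O)[O-]
F6 | step 17 | 9α-hydroxy-3α-(triethylsilyloxy)-11,12,13-trinoreremophilan-8α-yl acetate | CC[Si](CC)(CC)O[C@@H]1CC[C@H]2[C@H](O)[C@H](OC(C)=O)CC[C@]2(C)[C@H]1C
F7 | step 17 | 9α-(tert-butyldimethylsilyloxy)-3α-(triethylsilyloxy)-11,12,13-trinoreremophilan-8α-yl acetate | CC[Si](CC)(CC)O[C@@H]1CC[C@H]2[C@H](O[Si](C)(C)C(C)(C)C)[C@H](OC(C)=O)CC[C@]2(C)[C@H]1C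
F8 | step 17 | 9α-(tert-butyldimethylsilyloxy)-3α-(triethylsilyloxy)-11,12,13-trinoreremophilan-8α-ol | CC[Si](CC)(CC)O[C@@H]1CC[C@H]2[C@H](O[Si](C)(C)C(C)(C)C)[C@H](O)CC[C@]2(C)[C@H]1C
F9 | step 28 | tert-butyl (2Z,4S)-4-[(2Z)-hex-2-enoyloxy]hex-2-enoate | CCC/C=C\C(=O)O[C@H](/C=C\C(=O)OC(C)(C)C)CC
F10 | step 28 | (2Z,4S)-4-[(2Z)-hex-2-enoyloxy]hex-2-enoic acid | CCC/C=C\C(=O)O[C@H](/C=C\C(=O)O)CC
A1 | alternative 1 | 3-methyl-2-(3-oxopropyl)-3-vinylcyclohexan-1-one (chain trans to vinyl) | O=CCC[C@H]1C(=O)CCC[C@]1(C)C=C
A2 | alternative 1 | 3-methylcyclohex-2-en-1-one | CC1=CC(=O)CCC1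
A3 | alternative 1 | acrolein | C=CC=O
A4 | alternative 2 | 3-methoxy-4β,5β-dimethyl-9β-(tert-butyldimethylsilyloxy) bicyclic 1(10),2-diene (eremophilane numbering) | COC1=CC=C2[C@@H](O[Si](C)(C)C(C)(C)C)CCC[C@]2(C)[C@H]1C
A5 | alternative 2 | ring B triene, tert-butyl{[2-((1Z,3Z)-3-methoxypenta-1,3-dienyl)-3-methylcyclohex-2-en-1-yl]oxy}dimethylsilane | CC1=C(/C=C\C(OC)=C\C)[C@@H](O[Si](C)(C)C(C)(C)C)CCC1
A6 | alternative 3 | (+)-aristolochene, (4S,5R,7S)-eremophila-9,11-diene | C1CCC2=CC[C@H](C(C)=C)C[C@]2(C)[C@H]1C
A7 | alternative 3 | (2E,6E)-farnesyl diphosphate | CC(C)=CCC/C(C)=C/CC/C(C)=C/COP(=O)(O)OP(=O)(O)O
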